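**Retrosynthetic overview**
- Guajadial D ⇐ a phenol tethered to a cis-fused octalin alkene (C4=C5). The pyran ring is closed last by anti-selenoetherification and selenoxide syn-elimination, which forms the spiro C4–O bond and the C5=C6 alkene and relays the C6–H stereocentre to C4.
- That precursor ⇐ Negishi sp3–sp2 coupling (C15–C4) of a bicyclic enol triflate with a (2S)-2,2-diarylethylzinc reagent carrying the protected diformylphloroglucinol.
- Enol triflate ⇐ Diels–Alder of (S)-cryptone with a 2-silyloxybutadiene (ring B onto ring A; sets C1/C6 cis, anti to isopropyl), then the C10 methyl by methylenation/hydrogenation and Saegusa/α′-triflation/diimide for a regiodefined C4=C5.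
- Zinc reagent ⇐ stereospecific (inversion) arylation of (S)-styrene oxide by phloroglucinol (sets C1′), then twofold formylation.
- Ring order: ring A (organocatalytic Michael/aldol) → ring B (Diels–Alder) → preformed aromatic ring attached → pyran ring last.

Assumption: the target is taken exactly as drawn; cadinane locants are used for the terpene carbons of all intermediates (C1 and C6 ring fusion, C4 spiro carbon, C7 isopropyl carbon, C10 methyl carbon, C15 chroman CH2, C1′ benzylic CH).

**Step 1**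
Reactants: 1 3-methylbutanal; 2 but-3-en-2-one
Product: 3 (2S)-5-oxo-2-(propan-2-yl)hexanal
Conditions: (S)-2-(methoxydiphenylmethyl)pyrrolidine (5 mol %), ethyl 3,4-dihydroxybenzoate (20 mol %), neat, 4 °C
Reagents that add atoms: none
Why: Enamine-catalysed asymmetric Michael addition (diarylprolinol ether catalysis), in which the enone adds to the enamine face not shielded by the diphenylmethoxymethyl group, setting the future C7 centre as S.

**Step 2**
Reactants: 3 (2S)-5-oxo-2-(propan-2-yl)hexanal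
Product: 4 (4S)-4-(propan-2-yl)cyclohex-2-en-1-one
Conditions: LiOH (10 mol %), i-PrOH, 25 °C
Reagents that add atoms: none
Why: Intramolecular aldol condensation (methyl-ketone enolate onto the aldehyde, then E1cB dehydration) closes ring A, and the stereocentre becomes the γ-carbon of the enone, so mild catalytic base keeps its erosion small.

**Step 3**
Reactants: 2 but-3-en-2-one
Product: 5 2-(tert-butyldimethylsilyloxy)buta-1,3-diene
Conditions: TBSOTf, Et3N, Et2O, 0 → 25 °C
Reagents that add atoms: tert-butyldimethylsilyl trifluoromethanesulfonate, CC(C)(C)[Si](C)(C)OS(=O)(=O)C(F)(F)F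
Why: Soft enolisation and O-silylation of the methyl ketone (silyl enol ether formation) gives the electron-rich 2-silyloxydiene.

**Step 4**
Reactants: 4 (4S)-4-(propan-2-yl)cyclohex-2-en-1-one; 5 2-(tert-butyldimethylsilyloxy)buta-1,3-diene
Product: 6 (4S,4aS,8aS)-6-(tert-butyldimethylsilyloxy)-4-isopropyl-3,4,4a,5,8,8a-hexahydronaphthalen-1(2H)-one
Conditions: AlBr3/AlMe3 (10:1, 20 mol %), toluene/CH2Cl2, −5 °C
Reagents that add atoms: none
Why: Lewis-acid-catalysed Diels–Alder reaction in which the 2-silyloxy group directs the "para" adduct (oxygen on C4), suprafacial addition gives the cis ring fusion, and the diene adds anti to the neighbouring isopropyl group (the usual sense for 4-alkylcyclohexenones), setting C1 and C6.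

**Step 5**
Reactants: 6 (4S,4aS,8aS)-6-(tert-butyldimethylsilyloxy)-4-isopropyl-3,4,4a,5,8,8a-hexahydronaphthalen-1(2H)-one
Product: 7 (4S,4aS,8aS)-6-(tert-butyldimethylsilyloxy)-4-isopropyl-1-methylene-1,2,3,4,4a,5,8,8a-octahydronaphthalene
Conditions: Ph3PCH3Br, KOt-Bu, THF, 0 → 25 °C
Reagents that add atoms: methyltriphenylphosphonium bromide, C[P+](c1ccccc1)(c1ccccc1)c1ccccc1.[Br-]
Why: Wittig methylenation converts the C10 ketone into the exocyclic alkene while the silyl enol ether is inert, and fast olefination at low temperature outruns enolisation so the cis fusion at C1 is kept.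

**Step 6**
Reactants: 7 (4S,4aS,8aS)-6-(tert-butyldimethylsilyloxy)-4-isopropyl-1-methylene-1,2,3,4,4a,5,8,8a-octahydronaphthalene
Product: 8 (1R,4S,4aS,8aR)-6-(tert-butyldimethylsilyloxy)-4-isopropyl-1-methyl-1,2,3,4,4a,5,8,8a-octahydronaphthalene
Conditions: H2 (1 atm), RhCl(PPh3)3 (5 mol %), benzene, 25 °C
Reagents that add atoms: none
Why: Homogeneous hydrogenation with the sterically sensitive RhCl(PPh3)3 reduces only the 1,1-disubstituted alkene and delivers H2 to the convex face opposite the axial C1–C2 bond of ring B, so the C10 methyl ends cis to C2 and trans to the isopropyl group (10R).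

**Step 7**
Reactants: 8 (1R,4S,4aS,8aR)-6-(tert-butyldimethylsilyloxy)-4-isopropyl-1-methyl-1,2,3,4,4a,5,8,8a-octahydronaphthalene
Product: 9 (4aS,5R,8S,8aS)-8-isopropyl-5-methyl-4a,5,6,7,8,8a-hexahydronaphthalen-2(1H)-one
Conditions: Pd(OAc)2 (1.1 equiv), MeCN, 40 °C
Reagents that add atoms: none
Why: Saegusa–Ito oxidation (the regiodefined silyl enol ether transfers its enolate to Pd(OAc)2, then β-hydride elimination) gives the C2=C3 enone, after which C5 is the only enolisable α-position of the C4 ketone.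

**Step 8**
Reactants: 9 (4aS,5R,8S,8aS)-8-isopropyl-5-methyl-4a,5,6,7,8,8a-hexahydronaphthalen-2(1H)-one
Product: 11 (4aS,5R,8S,8aS)-8-isopropyl-5-methyl-4a,5,6,7,8,8a-hexahydronaphthalen-2-yl trifluoromethanesulfonate, via lithium dienolate 10 (not isolated)
Conditions: LiN(SiMe3)2, THF, −78 °C; PhNTf2, −78 → 0 °C
Reagents that add atoms: N-phenylbis(trifluoromethanesulfonimide), O=S(=O)(N(c1ccccc1)S(=O)(=O)C(F)(F)F)C(F)(F)F
Why: Kinetic α′-deprotonation gives the cross-conjugated dienolate and O-sulfonylation (enol triflate formation) fixes the C4=C5 double bond without any regiochemical choice.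

**Step 9**
Reactants: 11 (4aS,5R,8S,8aS)-8-isopropyl-5-methyl-4a,5,6,7,8,8a-hexahydronaphthalen-2-yl trifluoromethanesulfonate
Product: 12 (4aR,5R,8S,8aS)-8-isopropyl-5-methyl-3,4,4a,5,6,7,8,8a-octahydronaphthalen-2-yl trifluoromethanesulfonate
Conditions: 2-nitrobenzenesulfonylhydrazide, Et3N, CH2Cl2, 25 °C
Reagents that add atoms: none
Why: Diimide reduction (concerted syn transfer of H2) is far faster for the cis-disubstituted C2=C3 alkene than for the trisubstituted, electron-poor enol triflate alkene, so only the extra unsaturation is removed and no stereocentre is touched.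

**Step 10**
Reactants: 13 benzene-1,3,5-triol; 14 (2S)-2-phenyloxirane
Product: 15 2-[(1S)-2-hydroxy-1-phenylethyl]benzene-1,3,5-triol
Conditions: (CF3)2CHOH, 25 °C, epoxide added slowly to the triol held in threefold excess
Reagents that add atoms: none
Why: Friedel–Crafts-type arylative epoxide opening in a strongly hydrogen-bond-donating fluorinated alcohol, a pure 1:1 addition in which the ring carbon of the electron-rich phenol attacks the activated benzylic C–O bond in an SN2-like way with inversion, setting C1′ as S, while the excess of triol suppresses a second alkylation.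

**Step 11**
Reactants: 15 2-[(1S)-2-hydroxy-1-phenylethyl]benzene-1,3,5-triol
Product: 16 2,4,6-trihydroxy-5-[(1S)-2-hydroxy-1-phenylethyl]benzene-1,3-dicarbaldehyde
Conditions: POCl3, DMF, MeCN, 0 → 25 °C; H2O, 50 °C; K2CO3, MeOH, 25 °C
Reagents that add atoms: N,N-dimethylformamide, CN(C)C=O; water, O
Why: Twofold Vilsmeier–Haack formylation of the two free positions of the very electron-rich ring, with the primary alcohol formylated in passing and released again by the final methanolysis.

**Step 12**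
Reactants: 16 2,4,6-trihydroxy-5-[(1S)-2-hydroxy-1-phenylethyl]benzene-1,3-dicarbaldehyde
Product: 17 5-[(1S)-2-hydroxy-1-phenylethyl]-2,4,6-tris(methoxymethoxy)benzene-1,3-dicarbaldehyde
Conditions: MOMCl (3.3 equiv), K2CO3, DMF, 0 → 25 °C
Reagents that add atoms: chloromethyl methyl ether, COCCl
Why: Williamson-type O-alkylation of the three acidic, formyl-flanked phenoxides, which is much faster than reaction of the non-ionised primary alcohol.

**Step 13**
Reactants: 17 5-[(1S)-2-hydroxy-1-phenylethyl]-2,4,6-tris(methoxymethoxy)benzene-1,3-dicarbaldehyde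
Product: 18 5-[(1S)-2-iodo-1-phenylethyl]-2,4,6-tris(methoxymethoxy)benzene-1,3-dicarbaldehyde
Conditions: PPh3, I2, imidazole, CH2Cl2, 0 → 25 °C
Reagents that add atoms: iodine, II
Why: Appel iodination of the primary alcohol, possible now that the ortho phenols are masked and cannot close a dihydrobenzofuran, with the stereocentre one carbon away and untouched.

**Step 14**
Reactants: 18 5-[(1S)-2-iodo-1-phenylethyl]-2,4,6-tris(methoxymethoxy)benzene-1,3-dicarbaldehyde; 12 (4aR,5R,8S,8aS)-8-isopropyl-5-methyl-3,4,4a,5,6,7,8,8a-octahydronaphthalen-2-yl trifluoromethanesulfonate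
Product: 20 5-{(1S)-2-[(4aR,5R,8S,8aS)-8-isopropyl-5-methyl-3,4,4a,5,6,7,8,8a-octahydronaphthalen-2-yl]-1-phenylethyl}-2,4,6-tris(methoxymethoxy)benzene-1,3-dicarbaldehyde, via alkylzinc iodide 19 (not isolated)
Conditions: Zn dust, LiCl, THF, 40 °C; then 12, PdCl2(dppf) (5 mol %), THF, 50 °C
Reagents that add atoms: none
Why: Zinc insertion into the primary C–I bond and Negishi sp3–sp2 cross-coupling with the enol triflate form the C15–C4 bond, since alkylzinc halides do not add to the hindered aryl aldehydes and the bidentate ferrocenyl phosphine suppresses β-hydride elimination.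

**Step 15**
Reactants: 20 5-{(1S)-2-[(4aR,5R,8S,8aS)-8-isopropyl-5-methyl-3,4,4a,5,6,7,8,8a-octahydronaphthalen-2-yl]-1-phenylethyl}-2,4,6-tris(methoxymethoxy)benzene-1,3-dicarbaldehyde
Product: 21 2,4,6-trihydroxy-5-{(1S)-2-[(4aR,5R,8S,8aS)-8-isopropyl-5-methyl-3,4,4a,5,6,7,8,8a-octahydronaphthalen-2-yl]-1-phenylethyl}benzene-1,3-dicarbaldehyde
Conditions: HCl (2 M in MeOH), THF, 40 °C
Reagents that add atoms: none
Why: Acid-catalysed acetal exchange removes the three methoxymethyl ethers (activated by the ortho formyl groups) under conditions too mild to protonate the trisubstituted alkene.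

**Step 16**
Reactants: 21 2,4,6-trihydroxy-5-{(1S)-2-[(4aR,5R,8S,8aS)-8-isopropyl-5-methyl-3,4,4a,5,6,7,8,8a-octahydronaphthalen-2-yl]-1-phenylethyl}benzene-1,3-dicarbaldehyde
Product: 24 guajadial D, via C5 phenylselenide 22 (not isolated), via C5 selenoxide 23 (not isolated)
Conditions: PhSeCl (1.1 equiv), CH2Cl2, −78 °C; m-CPBA (1.1 equiv), −78 °C; i-Pr2NH, −78 → 25 °C
Reagents that add atoms: none
Why: Anti phenylselenoetherification then selenoxide syn-elimination: PhSe+ adds to C4=C5 on the convex face that carries H6 (away from the pseudo-axial C6–C7 bond), one of the two equivalent ortho phenols opens the seleniranium at tertiary C4 from the opposite face (6-exo, Markovnikov), and the selenoxide can only eliminate syn with H6, so the alkene moves to C5=C6 and the C6–H stereocentre is relayed to the spiro centre (4S), while an adduct from the wrong face has no syn hydrogen and cannot give the C4 epimer.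

**Compound list**
1 | 3-methylbutanal (isovaleraldehyde) | CC(C)CC=O | starting material
2 | but-3-en-2-one (methyl vinyl ketone) | CC(=O)C=C | starting material
3 | (2S)-5-oxo-2-(propan-2-yl)hexanal | CC(C)[C@@H](C=O)CCC(C)=O | intermediate
4 | (4S)-4-(propan-2-yl)cyclohex-2-en-1-one, (S)-cryptone | CC(C)[C@@H]1CCC(=O)C=C1 | intermediate
5 | 2-(tert-butyldimethylsilyloxy)buta-1,3-diene | C=CC(=C)O[Si](C)(C)C(C)(C)C | intermediate
6 | (4S,4aS,8aS)-6-(tert-butyldimethylsilyloxy)-4-isopropyl-3,4,4a,5,8,8a-hexahydronaphthalen-1(2H)-one (cis-fused; both ring-fusion H on the face of the isopropyl group) | CC(C)[C@@H]1CCC(=O)[C@H]2CC=C(O[Si](C)(C)C(C)(C)C)C[C@@H]12 | intermediate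
7 | (4S,4aS,8aS)-6-(tert-butyldimethylsilyloxy)-4-isopropyl-1-methylene-1,2,3,4,4a,5,8,8a-octahydronaphthalene | CC(C)[C@@H]1CCC(=C)[C@H]2CC=C(O[Si](C)(C)C(C)(C)C)C[C@@H]12 | intermediate
8 | (1R,4S,4aS,8aR)-6-(tert-butyldimethylsilyloxy)-4-isopropyl-1-methyl-1,2,3,4,4a,5,8,8a-octahydronaphthalene | CC(C)[C@@H]1CC[C@@H](C)[C@H]2CC=C(O[Si](C)(C)C(C)(C)C)C[C@@H]12 | intermediate
9 | (4aS,5R,8S,8aS)-8-isopropyl-5-methyl-4a,5,6,7,8,8a-hexahydronaphthalen-2(1H)-one | CC(C)[C@@H]1CC[C@@H](C)[C@H]2C=CC(=O)C[C@@H]12 | intermediate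
10 | lithium (4aS,5R,8S,8aS)-8-isopropyl-5-methyl-4a,5,6,7,8,8a-hexahydronaphthalen-2-olate (cross-conjugated dienolate) | CC(C)[C@@H]1CC[C@@H](C)[C@H]2C=CC(O[Li])=C[C@@H]12 | intermediate (not isolated)
11 | (4aS,5R,8S,8aS)-8-isopropyl-5-methyl-4a,5,6,7,8,8a-hexahydronaphthalen-2-yl trifluoromethanesulfonate | CC(C)[C@@H]1CC[C@@H](C)[C@H]2C=CC(OS(=O)(=O)C(F)(F)F)=C[C@@H]12 | intermediate
12 | (4aR,5R,8S,8aS)-8-isopropyl-5-methyl-3,4,4a,5,6,7,8,8a-octahydronaphthalen-2-yl trifluoromethanesulfonate | CC(C)[C@@H]1CC[C@@H](C)[C@H]2CCC(OS(=O)(=O)C(F)(F)F)=C[C@@H]12 | intermediate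
13 | benzene-1,3,5-triol (phloroglucinol) | Oc1cc(O)cc(O)c1 | starting material
14 | (2S)-2-phenyloxirane, (S)-styrene oxide | C1[C@@H](O1)c1ccccc1 | starting material
15 | 2-[(1S)-2-hydroxy-1-phenylethyl]benzene-1,3,5-triol | OC[C@@H](c1ccccc1)c1c(O)cc(O)cc1O | intermediate
16 | 2,4,6-trihydroxy-5-[(1S)-2-hydroxy-1-phenylethyl]benzene-1,3-dicarbaldehyde | OC[C@@H](c1ccccc1)c1c(O)c(C=O)c(O)c(C=O)c1O | intermediate
17 | 5-[(1S)-2-hydroxy-1-phenylethyl]-2,4,6-tris(methoxymethoxy)benzene-1,3-dicarbaldehyde | OC[C@@H](c1ccccc1)c1c(OCOC)c(C=O)c(OCOC)c(C=O)c1OCOC | intermediate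
18 | 5-[(1S)-2-iodo-1-phenylethyl]-2,4,6-tris(methoxymethoxy)benzene-1,3-dicarbaldehyde | IC[C@@H](c1ccccc1)c1c(OCOC)c(C=O)c(OCOC)c(C=O)c1OCOC | intermediate
19 | {(2S)-2-[3,5-diformyl-2,4,6-tris(methoxymethoxy)phenyl]-2-phenylethyl}zinc iodide | I[Zn]C[C@@H](c1ccccc1)c1c(OCOC)c(C=O)c(OCOC)c(C=O)c1OCOC | intermediate (not isolated)
20 | 5-{(1S)-2-[(4aR,5R,8S,8aS)-8-isopropyl-5-methyl-3,4,4a,5,6,7,8,8a-octahydronaphthalen-2-yl]-1-phenylethyl}-2,4,6-tris(methoxymethoxy)benzene-1,3-dicarbaldehyde | CC(C)[C@@H]1CC[C@@H](C)[C@H]2CCC(C[C@@H](c3ccccc3)c3c(OCOC)c(C=O)c(OCOC)c(C=O)c3OCOC)=C[C@@H]12 | intermediate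
21 | 2,4,6-trihydroxy-5-{(1S)-2-[(4aR,5R,8S,8aS)-8-isopropyl-5-methyl-3,4,4a,5,6,7,8,8a-octahydronaphthalen-2-yl]-1-phenylethyl}benzene-1,3-dicarbaldehyde | CC(C)[C@@H]1CC[C@@H](C)[C@H]2CCC(C[C@@H](c3ccccc3)c3c(O)c(C=O)c(O)c(C=O)c3O)=C[C@@H]12 | intermediate
22 | spirochroman carrying PhSe on C5 (selenium cis to H6, trans to the ring oxygen on C4; C6 still sp3) | CC(C)[C@@H]1CC[C@@H](C)[C@H]2CC[C@@]3([C@H]([Se]c4ccccc4)[C@@H]12)C[C@@H](c1ccccc1)c1c(O)c(C=O)c(O)c(C=O)c1O3 | intermediate (not isolated)
23 | selenoxide of 22 (both configurations at selenium) | CC(C)[C@@H]1CC[C@@H](C)[C@H]2CC[C@@]3([C@H]([Se](=O)c4ccccc4)[C@@H]12)C[C@@H](c1ccccc1)c1c(O)c(C=O)c(O)c(C=O)c1O3 | intermediate (not isolated)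
24 | guajadial D | CC(C)[C@@H]1CC[C@@H](C)[C@H]2CC[C@@]3(C=C12)C[C@@H](c1ccccc1)c1c(O)c(C=O)c(O)c(C=O)c1O3 | target

**Totals**
Total step count: 16. Longest linear sequence: 11 steps (steps 1, 2, 4 to 9, 14, 15, 16).

**The three steps most likely to fail**

Step 16 (seleno-relay). The risks are slow attack by the acidic, hydrogen-bonded phenol, selenium adding to the wrong alkene face (material loss only), and loss during the elimination. The fallback sets out from 21 and returns at 24 by a Wacker-type oxidative cyclisation: PdCl2(MeCN)2 (10 mol %), LiCl, p-benzoquinone, THF, 25 to 40 °C. Under chloride-rich conditions the phenol attacks the coordinated alkene anti to the metal, and only the adduct with divalent palladium on C5 syn to H6 can undergo β-hydride elimination (the other reverts), which gives 24 directly. If syn-oxypalladation operated instead, the C4 epimer would form, so the outcome must be checked. This fallback makes no new compound (F0).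

Step 14 (Negishi coupling of a zinc reagent that carries two aldehydes). The risks are sluggish zinc insertion, intramolecular addition to a formyl group, or β-hydride elimination. The fallback postpones the formylation; it sets out from 15 and returns at 21. Selective phenol protection (MOMCl, K2CO3, DMF) gives (2S)-2-phenyl-2-[2,4,6-tris(methoxymethoxy)phenyl]ethanol F1. Appel iodination gives 2-[(1S)-2-iodo-1-phenylethyl]-1,3,5-tris(methoxymethoxy)benzene F2. Zinc insertion (Zn, LiCl, THF) gives the aldehyde-free alkylzinc iodide F3, which is coupled in the same flask with 12 (PdCl2(dppf)) to the tris(methoxymethyl) ether F4. HCl in MeOH frees the phloroglucinol F5, and a twofold Vilsmeier–Haack formylation (POCl3, DMF, 0 °C; then water) gives 21. The cost is a late formylation in the presence of the alkene.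

Step 9 (partial diimide reduction of the dienyl triflate). The risks are over-reduction or a slow reaction of the conjugated diene. The fallback sets out from 11 and returns at 20: the zinc reagent 19 is coupled first with 11 (PdCl2(dppf), THF, 50 °C) to the 2-alkyl-1,3-diene F6. Its cis-disubstituted C2=C3 bond is then reduced with diimide generated from dipotassium azodicarboxylate and AcOH in MeOH, a hydrazine-free source that spares the aldehydes.

**Further compounds**
F0 | step 16 | none | none
F1 | step 14 | (2S)-2-phenyl-2-[2,4,6-tris(methoxymethoxy)phenyl]ethanol | OC[C@@H](c1ccccc1)c1c(OCOC)cc(OCOC)cc1OCOC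
F2 | step 14 | 2-[(1S)-2-iodo-1-phenylethyl]-1,3,5-tris(methoxymethoxy)benzene | IC[C@@H](c1ccccc1)c1c(OCOC)cc(OCOC)cc1OCOC
F3 | step 14 | {(2S)-2-phenyl-2-[2,4,6-tris(methoxymethoxy)phenyl]ethyl}zinc iodide | I[Zn]C[C@@H](c1ccccc1)c1c(OCOC)cc(OCOC)cc1OCOC
F4 | step 14 | 2-{(1S)-2-[(4aR,5R,8S,8aS)-8-isopropyl-5-methyl-3,4,4a,5,6,7,8,8a-octahydronaphthalen-2-yl]-1-phenylethyl}-1,3,5-tris(methoxymethoxy)benzene | CC(C)[C@@H]1CC[C@@H](C)[C@H]2CCC(C[C@@H](c3ccccc3)c3c(OCOC)cc(OCOC)cc3OCOC)=C[C@@H]12
F5 | step 14 | 2-{(1S)-2-[(4aR,5R,8S,8aS)-8-isopropyl-5-methyl-3,4,4a,5,6,7,8,8a-octahydronaphthalen-2-yl]-1-phenylethyl}benzene-1,3,5-triol | CC(C)[C@@H]1CC[C@@H](C)[C@H]2CCC(C[C@@H](c3ccccc3)c3c(O)cc(O)cc3O)=C[C@@H]12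
F6 | step 9 | 5-{(1S)-2-[(4aS,5R,8S,8aS)-8-isopropyl-5-methyl-4a,5,6,7,8,8a-hexahydronaphthalen-2-yl]-1-phenylethyl}-2,4,6-tris(methoxymethoxy)benzene-1,3-dicarbaldehyde | CC(C)[C@@H]1CC[C@@H](C)[C@H]2C=CC(C[C@@H](c3ccccc3)c3c(OCOC)c(C=O)c(OCOC)c(C=O)c3OCOC)=C[C@@H]12
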